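**Plan**

- Retrosynthesis: after removal of the three protecting groups, ring C is cut at the C4–C4a aryl ketone bond, then at the O1–C2 ether bond. The C2/C3 oxygens go back to a trans epoxide and its E-cinnamamide (Heck bond to ring B), and the two aryl–prenyl bonds are cut last.
- Enabling feature: the C4 carbonyl sits on C4a, the ring A carbon ortho to the O1 ether oxygen. A bromine at C4a and an N-methoxy-N-methyl amide at C4, on a preformed O1–C2 ether, therefore let ring C close by aryllithium acylation without touching C2 or C3.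
- Forward: rings A and B start as halophenols and are prenylated. Phenol 7 (ring A) and epoxy amide 14 (ring B with C2, C3, C4) are joined through O1–C2, the C3 hydroxyl is silylated, ring C is closed, and one acid step frees all three hydroxyls.
- Stereochemistry: a Sm–BINOL-catalysed epoxidation sets C2 and C3 as the (2R,3S) trans epoxide. SN2 opening by the ring A phenoxide inverts the benzylic carbon to the anti (2R,3R) pair, which is the trans (2R,3R) pair of the target and is not touched again.

Key step: step 11

Assumption: with (S)-BINOL the samarium catalyst is taken to deliver the (2R,3S) epoxide, by analogy with the facial sense of this catalyst family on E-enones and E-cinnamamides; if the sense were opposite, (R)-BINOL would be used.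

**Route**

Step 1
Reactants: 1 4,6-dibromoresorcinol
Product: 2 2,4-dibromo-5-(methoxymethoxy)phenol
Conditions: MOMCl (1.0 equiv), iPr2NEt, CH2Cl2, 0 °C to rt
Reagents that add atoms: chloromethyl methyl ether (MOMCl), COCCl
Why: O-alkylation of a phenol (Williamson type); the two hydroxyls of 1 are equivalent, so only one mono-ether can form, and unreacted 1 and the bis-ether are separated and recycled.

Step 2
Reactants: 2 2,4-dibromo-5-(methoxymethoxy)phenol
Product: 3 [2,4-dibromo-5-(methoxymethoxy)phenoxy]tri(propan-2-yl)silane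
Conditions: TIPSCl, imidazole, DMF, 40 °C
Reagents that add atoms: chlorotri(propan-2-yl)silane (TIPSCl), CC(C)[Si](Cl)(C(C)C)C(C)C
Why: standard silylation of a phenol; the bulky, non-coordinating silyl ether is chosen to shield the bromine next to it in the following exchange.

Step 3
Reactants: 3 [2,4-dibromo-5-(methoxymethoxy)phenoxy]tri(propan-2-yl)silane; 4 prenyl bromide (1-bromo-3-methylbut-2-ene)
Product: 6 [2-bromo-5-(methoxymethoxy)-4-(3-methylbut-2-enyl)phenoxy]tri(propan-2-yl)silane, via aryllithium 5 (not isolated)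
Conditions: n-BuLi (0.98 equiv), THF, −78 °C; then CuI (10 mol %), prenyl bromide, −78 to 0 °C
Reagents that add atoms: none
Why: bromine–lithium exchange followed by copper-catalysed SN2 allylation; exchange is expected at the bromine flanked by the chelating methoxymethoxy group and not at the one beside the silyloxy group, the slight deficit of n-BuLi letting any wrong aryllithium equilibrate to the chelated one, and attack at the unhindered CH2 of prenyl bromide gives the linear prenyl arene.

Step 4
Reactants: 6 [2-bromo-5-(methoxymethoxy)-4-(3-methylbut-2-enyl)phenoxy]tri(propan-2-yl)silane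
Product: 7 2-bromo-5-(methoxymethoxy)-4-(3-methylbut-2-enyl)phenol
Conditions: Bu4NF, AcOH, THF, 0 °C
Reagents that add atoms: none
Why: fluoride cleavage of an aryl silyl ether; the acetal, the aryl bromide and the alkene are inert to buffered fluoride.

Step 5
Reactants: 8 4-bromo-2-iodophenol
Product: 9 4-bromo-2-iodo-1-(methoxymethoxy)benzene
Conditions: MOMCl, iPr2NEt, CH2Cl2, 0 °C to rt
Reagents that add atoms: chloromethyl methyl ether (MOMCl), COCCl
Why: O-alkylation of a phenol (Williamson type), giving an acetal that survives the organometallic and basic steps ahead.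

Step 6
Reactants: 9 4-bromo-2-iodo-1-(methoxymethoxy)benzene; 4 prenyl bromide
Product: 11 4-bromo-1-(methoxymethoxy)-2-(3-methylbut-2-enyl)benzene, via arylmagnesium chloride 10 (not isolated)
Conditions: iPrMgCl·LiCl, THF, −20 °C; then CuI (10 mol %), prenyl bromide, −20 to 0 °C
Reagents that add atoms: none
Why: Knochel-type iodine–magnesium exchange, far faster at C–I than at C–Br and helped by the ortho acetal oxygen, then copper-catalysed SN2 allylation to the linear prenyl arene.

Step 7
Reactants: 11 4-bromo-1-(methoxymethoxy)-2-(3-methylbut-2-enyl)benzene; 12 N-methoxy-N-methylacrylamide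
Product: 13 (E)-N-methoxy-3-[4-(methoxymethoxy)-3-(3-methylbut-2-enyl)phenyl]-N-methylprop-2-enamide
Conditions: Pd(OAc)2 (5 mol %), P(o-tol)3 (10 mol %), Et3N, DMF, 100 °C
Reagents that add atoms: none
Why: Mizoroki–Heck reaction of an aryl bromide with an acrylamide; insertion into the monosubstituted electron-poor alkene is much faster than into the trisubstituted prenyl alkene, and syn β-hydride elimination gives the E isomer.

Step 8
Reactants: 13 (E)-N-methoxy-3-[4-(methoxymethoxy)-3-(3-methylbut-2-enyl)phenyl]-N-methylprop-2-enamide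
Product: 14 (2R,3S)-N-methoxy-3-[4-(methoxymethoxy)-3-(3-methylbut-2-enyl)phenyl]-N-methyloxirane-2-carboxamide
Conditions: Sm(OiPr)3 (10 mol %), (S)-BINOL (10 mol %), Ph3As=O (10 mol %), TBHP (decane), 4 Å MS, THF, rt
Reagents that add atoms: tert-butyl hydroperoxide (TBHP), CC(C)(C)OO
Why: lanthanide–BINOL-catalysed nucleophilic epoxidation of a tertiary α,β-unsaturated amide (Shibasaki epoxidation, Weitz–Scheffer type); the samarium-bound peroxide adds only to the conjugated alkene, the BINOL ligand selects the enantioface and so fixes both C2 and C3, and the E geometry becomes the trans epoxide.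

Step 9
Reactants: 14 (2R,3S)-N-methoxy-3-[4-(methoxymethoxy)-3-(3-methylbut-2-enyl)phenyl]-N-methyloxirane-2-carboxamide; 7 2-bromo-5-(methoxymethoxy)-4-(3-methylbut-2-enyl)phenol
Product: 16 (2R,3R)-3-[2-bromo-5-(methoxymethoxy)-4-(3-methylbut-2-enyl)phenoxy]-2-hydroxy-N-methoxy-3-[4-(methoxymethoxy)-3-(3-methylbut-2-enyl)phenyl]-N-methylpropanamide, via caesium phenoxide 15 (not isolated)
Conditions: 7 (1.3 equiv), Cs2CO3 (0.3 equiv), DMF, 60 °C
Reagents that add atoms: none
Why: base-catalysed SN2 opening of a 3-aryl glycidic amide by a phenoxide; attack at the benzylic C3 (activated by the aryl group, while attack next to the carbonyl at C2 is disfavoured) proceeds with inversion, turning 3S into 3R with C2 untouched, which gives the anti (2R,3R) pair that becomes the trans C2/C3 pair of the target.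

Step 10
Reactants: 16 (the hydroxy amide from step 9)
Product: 17 (2R,3R)-3-[2-bromo-5-(methoxymethoxy)-4-(3-methylbut-2-enyl)phenoxy]-N-methoxy-3-[4-(methoxymethoxy)-3-(3-methylbut-2-enyl)phenyl]-N-methyl-2-(triethylsilyloxy)propanamide
Conditions: TESCl, imidazole, DMAP (cat.), DMF, rt
Reagents that add atoms: chlorotriethylsilane (TESCl), CC[Si](Cl)(CC)CC
Why: silylation of a secondary alcohol; the ether removes the acidic OH before the organolithium step and later falls off in the same acid step as the acetals.

Step 11
Reactants: 17 (the silyl ether from step 10)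
Product: 20 (2R,3R)-7-(methoxymethoxy)-2-[4-(methoxymethoxy)-3-(3-methylbut-2-enyl)phenyl]-6-(3-methylbut-2-enyl)-3-(triethylsilyloxy)-2,3-dihydro-4H-chromen-4-one, via aryllithium 18 (not isolated), via tetrahedral adduct 19 (not isolated)
Conditions: t-BuLi (2.1 equiv), THF, −78 °C; then AcOH, −78 °C to rt
Reagents that add atoms: none
Why: t-BuLi exchanges the C4a bromine (its second equivalent destroys the tert-butyl bromide formed) and aryllithium 18 adds to the amide carbonyl to make the C4–C4a bond, the N-methoxy oxygen chelating lithium in tetrahedral adduct 19 so that the ketone is released only by the AcOH quench. The closest known reaction type is the Parham cyclisation, halogen–lithium exchange followed by intramolecular acylation with an N-methoxy-N-methyl amide, which is established for chroman-4-ones and other benzo-fused ketones. Ring C closes in the 6-exo-trig mode, the carbanion being fixed ortho to O1 on ring A. No stereocentre is formed; C2 and C3 come unchanged from 17, and because the carbonyl is unmasked only after all base is consumed, C3 is never an enolisable position under basic conditions. The step needs chemoselectivity for exchange and closure over removal of the C3 proton with β-loss of the ring A aryloxide, over addition of t-BuLi to the amide, and over metalation next to the acetals or at the benzylic prenyl CH2 groups. This is secured by the speed of bromine–lithium exchange at −78 °C, by the six-membered intramolecular closure that follows at once, and by the silyl ether that screens the C3 proton.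

Step 12
Reactants: 20 (the protected dihydroflavonol from step 11)
Product: 21 lespeflorin B1, (2R,3R)-3,7-dihydroxy-2-[4-hydroxy-3-(3-methylbut-2-enyl)phenyl]-6-(3-methylbut-2-enyl)-2,3-dihydro-4H-chromen-4-one
Conditions: 3 M aq. HCl, MeOH, 40 °C
Reagents that add atoms: none
Why: acid-catalysed acetal solvolysis cleaves both aryl methoxymethyl ethers and the triethylsilyl ether is solvolysed in the same pot; dilute acid at mild temperature is not expected to cyclise the ortho-prenyl phenols to chromans or to epimerise the trans C2/C3 pair.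

**Compound list**

1 | 4,6-dibromoresorcinol | Oc1cc(O)c(Br)cc1Br | starting material
2 | 2,4-dibromo-5-(methoxymethoxy)phenol | Oc1cc(OCOC)c(Br)cc1Br | intermediate
3 | [2,4-dibromo-5-(methoxymethoxy)phenoxy]tri(propan-2-yl)silane | CC(C)[Si](Oc1cc(OCOC)c(Br)cc1Br)(C(C)C)C(C)C | intermediate
4 | prenyl bromide (1-bromo-3-methylbut-2-ene) | CC(C)=CCBr | starting material
5 | [2-bromo-4-lithio-5-(methoxymethoxy)phenoxy]tri(propan-2-yl)silane | CC(C)[Si](Oc1cc(OCOC)c([Li])cc1Br)(C(C)C)C(C)C | intermediate (not isolated)
6 | [2-bromo-5-(methoxymethoxy)-4-(3-methylbut-2-enyl)phenoxy]tri(propan-2-yl)silane | CC(C)[Si](Oc1cc(OCOC)c(CC=C(C)C)cc1Br)(C(C)C)C(C)C | intermediate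
7 | 2-bromo-5-(methoxymethoxy)-4-(3-methylbut-2-enyl)phenol | Oc1cc(OCOC)c(CC=C(C)C)cc1Br | intermediate
8 | 4-bromo-2-iodophenol | Oc1ccc(Br)cc1I | starting material
9 | 4-bromo-2-iodo-1-(methoxymethoxy)benzene | COCOc1ccc(Br)cc1I | intermediate
10 | [5-bromo-2-(methoxymethoxy)phenyl]magnesium chloride | COCOc1ccc(Br)cc1[Mg]Cl | intermediate (not isolated)
11 | 4-bromo-1-(methoxymethoxy)-2-(3-methylbut-2-enyl)benzene | COCOc1ccc(Br)cc1CC=C(C)C | intermediate
12 | N-methoxy-N-methylacrylamide | C=CC(=O)N(C)OC | starting material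
13 | (E)-N-methoxy-3-[4-(methoxymethoxy)-3-(3-methylbut-2-enyl)phenyl]-N-methylprop-2-enamide | CC(C)=CCc1cc(/C=C/C(=O)N(C)OC)ccc1OCOC | intermediate
14 | (2R,3S)-N-methoxy-3-[4-(methoxymethoxy)-3-(3-methylbut-2-enyl)phenyl]-N-methyloxirane-2-carboxamide | CC(C)=CCc1cc([C@@H]2O[C@H]2C(=O)N(C)OC)ccc1OCOC | intermediate
15 | caesium 2-bromo-5-(methoxymethoxy)-4-(3-methylbut-2-enyl)phenoxide | [Cs+].[O-]c1cc(OCOC)c(CC=C(C)C)cc1Br | intermediate (not isolated)
16 | (2R,3R)-3-[2-bromo-5-(methoxymethoxy)-4-(3-methylbut-2-enyl)phenoxy]-2-hydroxy-N-methoxy-3-[4-(methoxymethoxy)-3-(3-methylbut-2-enyl)phenyl]-N-methylpropanamide | CC(C)=CCc1cc([C@@H](Oc2cc(OCOC)c(CC=C(C)C)cc2Br)[C@@H](O)C(=O)N(C)OC)ccc1OCOC | intermediate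
17 | (2R,3R)-3-[2-bromo-5-(methoxymethoxy)-4-(3-methylbut-2-enyl)phenoxy]-N-methoxy-3-[4-(methoxymethoxy)-3-(3-methylbut-2-enyl)phenyl]-N-methyl-2-(triethylsilyloxy)propanamide | CC(C)=CCc1cc([C@@H](Oc2cc(OCOC)c(CC=C(C)C)cc2Br)[C@@H](O[Si](CC)(CC)CC)C(=O)N(C)OC)ccc1OCOC | intermediate (key-step precursor)
18 | aryllithium from 17, lithium in place of bromine at C4a | CC(C)=CCc1cc([C@@H](Oc2cc(OCOC)c(CC=C(C)C)cc2[Li])[C@@H](O[Si](CC)(CC)CC)C(=O)N(C)OC)ccc1OCOC | intermediate (not isolated)
19 | lithium alkoxide of the C4 N-methoxy-N-methyl hemiaminal of 20 (C4 configuration undefined) | CC(C)=CCc1cc([C@H]2Oc3cc(OCOC)c(CC=C(C)C)cc3C(O[Li])(N(C)OC)[C@@H]2O[Si](CC)(CC)CC)ccc1OCOC | intermediate (not isolated)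
20 | (2R,3R)-7-(methoxymethoxy)-2-[4-(methoxymethoxy)-3-(3-methylbut-2-enyl)phenyl]-6-(3-methylbut-2-enyl)-3-(triethylsilyloxy)-2,3-dihydro-4H-chromen-4-one | CC(C)=CCc1cc([C@H]2Oc3cc(OCOC)c(CC=C(C)C)cc3C(=O)[C@@H]2O[Si](CC)(CC)CC)ccc1OCOC | intermediate (key-step product)
21 | lespeflorin B1, (2R,3R)-3,7-dihydroxy-2-[4-hydroxy-3-(3-methylbut-2-enyl)phenyl]-6-(3-methylbut-2-enyl)-2,3-dihydro-4H-chromen-4-one | CC(C)=CCc1cc([C@H]2Oc3cc(O)c(CC=C(C)C)cc3C(=O)[C@@H]2O)ccc1O | target

**Step count and risks**

Total: 12 steps. Longest linear sequence: 8 steps (steps 1–4 or 5–8, then 9–12).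

Steps most likely to fail:

1. Step 9. The hindered, weakly nucleophilic ortho-bromophenoxide may attack the amide-bearing epoxide too slowly. Ionisation of the para-alkoxybenzylic C–O bond could then compete, with loss of clean inversion at the benzylic carbon or attack at C2. The fallback forms the ether on the epoxy alcohol, where phenoxide opening at the benzylic carbon of 3-arylglycidols is established. It sets out from bromide 11 (with phenol 7) and comes back at hydroxy amide 16.
   - Heck reaction of 11 with methyl acrylate (Pd(OAc)2, P(o-tol)3, Et3N) would give methyl (E)-3-[4-(methoxymethoxy)-3-(3-methylbut-2-enyl)phenyl]prop-2-enoate F1.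
   - iBu2AlH reduction would give (E)-3-[4-(methoxymethoxy)-3-(3-methylbut-2-enyl)phenyl]prop-2-en-1-ol F2.
   - Sharpless asymmetric epoxidation (Ti(OiPr)4, L-(+)-diethyl tartrate, TBHP, 4 Å MS, −20 °C), which leaves the prenyl alkene alone, would give [(2S,3S)-3-[4-(methoxymethoxy)-3-(3-methylbut-2-enyl)phenyl]oxiran-2-yl]methanol F3.
   - F3 would not be stored but opened at once with the sodium salt of 7 (NaOH, water/dioxane, 70 °C) to (2S,3R)-3-[2-bromo-5-(methoxymethoxy)-4-(3-methylbut-2-enyl)phenoxy]-3-[4-(methoxymethoxy)-3-(3-methylbut-2-enyl)phenyl]propane-1,2-diol F4.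
   - TEMPO/PhI(OAc)2 in MeCN/water would oxidise only the primary alcohol to (2R,3R)-3-[2-bromo-5-(methoxymethoxy)-4-(3-methylbut-2-enyl)phenoxy]-2-hydroxy-3-[4-(methoxymethoxy)-3-(3-methylbut-2-enyl)phenyl]propanoic acid F5.
   - Carbodiimide coupling (EDC, HOBt) with N,O-dimethylhydroxylamine hydrochloride would give 16.

2. Step 8. Conjugate addition of the samarium peroxide to an electron-rich cinnamoyl Weinreb amide may be sluggish, giving incomplete conversion and erosion of the enantiomeric purity by slow background epoxidation. The fallback moves the epoxidation to a far more electrophilic acyl imidazole and installs the amide afterwards. It sets out from bromide 11 and comes back at epoxy amide 14.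
   - Heck reaction of 11 with acrylic acid would give (E)-3-[4-(methoxymethoxy)-3-(3-methylbut-2-enyl)phenyl]prop-2-enoic acid F6.
   - Carbonyldiimidazole would convert it into (E)-1-(imidazol-1-yl)-3-[4-(methoxymethoxy)-3-(3-methylbut-2-enyl)phenyl]prop-2-en-1-one F7.
   - La(OiPr)3/(S)-BINOL/Ph3As=O with excess TBHP would exchange imidazole for tert-butylperoxide and epoxidise, giving tert-butyl (2R,3S)-3-[4-(methoxymethoxy)-3-(3-methylbut-2-enyl)phenyl]oxirane-2-carboperoxoate F8.
   - F8 would be treated in the same flask with N,O-dimethylhydroxylamine to give 14.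

3. Step 3. Exchange may occur at the wrong bromine or at both, so that site selectivity is poor and the regioisomeric prenyl arene is carried along. The fallback changes the selection principle from chelation of an aryl anion to steric control of oxidative addition. It sets out from dibromide 3 and comes back at 6 with no new compound: a linear-selective Negishi coupling of 3 with prenylzinc bromide (Pd(OAc)2, CPhos, THF, rt), in which zerovalent palladium is expected to insert into the C–Br bond beside the small methoxymethoxy group and not into the one flanked by the triisopropylsilyloxy group.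

**Further compounds**

F1 | step 9 | methyl (E)-3-[4-(methoxymethoxy)-3-(3-methylbut-2-enyl)phenyl]prop-2-enoate | CC(C)=CCc1cc(/C=C/C(=O)OC)ccc1OCOC
F2 | step 9 | (E)-3-[4-(methoxymethoxy)-3-(3-methylbut-2-enyl)phenyl]prop-2-en-1-ol | CC(C)=CCc1cc(/C=C/CO)ccc1OCOC
F3 | step 9 | [(2S,3S)-3-[4-(methoxymethoxy)-3-(3-methylbut-2-enyl)phenyl]oxiran-2-yl]methanol | CC(C)=CCc1cc([C@@H]2O[C@H]2CO)ccc1OCOC
F4 | step 9 | (2S,3R)-3-[2-bromo-5-(methoxymethoxy)-4-(3-methylbut-2-enyl)phenoxy]-3-[4-(methoxymethoxy)-3-(3-methylbut-2-enyl)phenyl]propane-1,2-diol | CC(C)=CCc1cc([C@@H](Oc2cc(OCOC)c(CC=C(C)C)cc2Br)[C@@H](O)CO)ccc1OCOC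
F5 | step 9 | (2R,3R)-3-[2-bromo-5-(methoxymethoxy)-4-(3-methylbut-2-enyl)phenoxy]-2-hydroxy-3-[4-(methoxymethoxy)-3-(3-methylbut-2-enyl)phenyl]propanoic acid | CC(C)=CCc1cc([C@@H](Oc2cc(OCOC)c(CC=C(C)C)cc2Br)[C@@H](O)C(=O)O)ccc1OCOC
F6 | step 8 | (E)-3-[4-(methoxymethoxy)-3-(3-methylbut-2-enyl)phenyl]prop-2-enoic acid | CC(C)=CCc1cc(/C=C/C(=O)O)ccc1OCOC
F7 | step 8 | (E)-1-(imidazol-1-yl)-3-[4-(methoxymethoxy)-3-(3-methylbut-2-enyl)phenyl]prop-2-en-1-one | CC(C)=CCc1cc(/C=C/C(=O)n2ccnc2)ccc1OCOC
F8 | step 8 | tert-butyl (2R,3S)-3-[4-(methoxymethoxy)-3-(3-methylbut-2-enyl)phenyl]oxirane-2-carboperoxoate | CC(C)=CCc1cc([C@@H]2O[C@H]2C(=O)OOC(C)(C)C)ccc1OCOC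
F0 | step 3 | none | none
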